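**Plan**

- Retrosynthesis: the quinone methide is traced back to a triaryl carbinol (C–O), the tolane is cut at its aryl–C(sp) bond, and the terminal alkyne carbon is cut from the carbon on C6 (lactol homologation). Ring A is then cut at C2–C3, C4–C5 and C6–C1, and last the ester C–O and the carbinol–alkyne C–C bonds.
- Enabling feature: in ring A, C3 and C4 are adjacent CH positions and can come from acetylene. C1 bears the future quinone-methide carbon at the carbinol level, and C6 bears the future alkyne carbon, which at the carboxyl level can be esterified to the carbinol oxygen. C2≡C1 and C6≡C5 then sit in a 1,6-diyne with a C–O–C(=O) tether.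
- Forward: acetylide addition to a diaryl ketone and O-acylation give the diyne ester. Rhodium closes the five-membered lactone and ring A in one step. The phenol protecting groups are exchanged, the lactone carbonyl becomes an ethynyl group, a Sonogashira coupling adds the last ring, and acid unmasks phenols, alcohol and quinone methide.
- Stereochemistry: selaginellin has no stereocentre, and its exocyclic C=C is not stereogenic because the dienone is symmetric. The only stereocentre on the way, a lactol carbon, is racemic and is erased one step later.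
- Design point: the two phenols on the carbinol carbon travel as pivalates up to the cycloaddition, so the tertiary propargylic ester does not ionize. Once that carbon is locked in the lactone they are changed to acid-labile methoxymethyl (MOM) ethers.

Key step: step 4

Assumption: the two silyl-protected alkynes used as starting materials are taken as catalogue compounds; each is otherwise one silylation away from the parent alcohol or phenol.

**Route**

Step 1
Reactants: 1 4,4'-dihydroxybenzophenone
Product: 2 4,4'-bis(pivaloyloxy)benzophenone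
Conditions: PivCl, Et3N, DMAP (cat.), CH2Cl2, 0 °C → rt
Reagents that add atoms: pivaloyl chloride, CC(C)(C)C(Cl)=O
Why: DMAP-catalysed O-acylation of the phenols; the pivaloyloxy groups are only weakly donating, so the later carbinol carbon is about as ionizable as in a 1,1-diphenylpropargyl ester, and their bulk should resist the acetylide of step 3.

Step 2
Reactants: 3 tert-butyldimethyl(prop-2-yn-1-yloxy)silane
Product: 4 4-[(tert-butyldimethylsilyl)oxy]but-2-ynoic acid
Conditions: n-BuLi, THF, −78 °C; CO2 (gas), −78 → 0 °C; cold 1 M HCl to pH 3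
Reagents that add atoms: carbon dioxide, O=C=O
Why: Deprotonation of the terminal alkyne and carboxylation of the lithium acetylide is a standard route to alkynoic acids, and the primary silyl ether should survive a brief cold acidification.

Step 3
Reactants: 5 tert-butyl(4-ethynylphenoxy)dimethylsilane, 2 4,4'-bis(pivaloyloxy)benzophenone, 4 4-[(tert-butyldimethylsilyl)oxy]but-2-ynoic acid
Product: 8 3-{4-[(tert-butyldimethylsilyl)oxy]phenyl}-1,1-bis{4-[(2,2-dimethylpropanoyl)oxy]phenyl}prop-2-yn-1-yl 4-[(tert-butyldimethylsilyl)oxy]but-2-ynoate, via lithium propargylic alkoxide 6 (not isolated), via silyloxybutynoyl chloride 7 (not isolated)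
Conditions: 5, n-BuLi, THF, −78 °C; add 2, −78 → −20 °C; add 7 [from 4, 1-chloro-N,N,2-trimethylprop-1-en-1-amine, CH2Cl2, 0 °C → rt], −78 → 0 °C; pH 7 phosphate buffer; Et3N-washed silica
Reagents that add atoms: none
Why: 1,2-Addition of the lithium acetylide to the diaryl ketone (carbonyl alkynylation) and in situ O-acylation of the tertiary lithium alkoxide with an acid chloride made under neutral conditions (Ghosez reagent) should outrun attack on the hindered pivalates, and the carbinol never meets acid.

Step 4
Reactants: 8 3-{4-[(tert-butyldimethylsilyl)oxy]phenyl}-1,1-bis{4-[(2,2-dimethylpropanoyl)oxy]phenyl}prop-2-yn-1-yl 4-[(tert-butyldimethylsilyl)oxy]but-2-ynoate, 9 acetylene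
Product: 10 4-{4-[(tert-butyldimethylsilyl)oxy]phenyl}-7-{[(tert-butyldimethylsilyl)oxy]methyl}-3,3-bis{4-[(2,2-dimethylpropanoyl)oxy]phenyl}-2-benzofuran-1(3H)-one
Conditions: [Rh(cod)2]BF4 (5 mol%), rac-BINAP (5 mol%), CH2Cl2, H2 (1 atm) then purge; acetylene (1 atm, freed of acetone); 8 added slowly by syringe pump, rt
Reagents that add atoms: none
Why: Hydrogenation frees the cationic monovalent rhodium–BINAP fragment from cod; it binds both alkynes of 8 and couples them oxidatively to a rhodacyclopentadiene, forming the C6–C1 bond, after which acetylene inserts and reductive elimination forms C2–C3 and C4–C5 and releases the catalyst. The closest known reaction type is the rhodium-catalysed [2+2+2] cross-cyclotrimerization of ester-linked 1,6-diynes with monoalkynes, an established route to phthalides. The five-membered lactone closes in the oxidative coupling, where the ester tether forces the two inner alkyne carbons together (a 5-exo-type metallacycle annulation); ring A closes by two-carbon insertion and reductive elimination from the seven-membered rhodacycle, with acetylene supplying the adjacent CH positions C3 and C4. No stereocentre is formed, and there is no regiochemical question because acetylene is symmetric. The step needs cross- over self-trimerization of 8 and cyclization over ionization or 1,3-acyloxy shift of the tertiary propargylic ester: the tether makes the first coupling intramolecular, both alkynes of 8 are internal and hindered so a second molecule of 8 competes poorly with excess acetylene while 8 is kept dilute, and the pivaloyloxy groups keep the carbinol carbon from ionizing at room temperature.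

Step 5
Reactants: 10 4-{4-[(tert-butyldimethylsilyl)oxy]phenyl}-7-{[(tert-butyldimethylsilyl)oxy]methyl}-3,3-bis{4-[(2,2-dimethylpropanoyl)oxy]phenyl}-2-benzofuran-1(3H)-one
Product: 11 7-{[(tert-butyldimethylsilyl)oxy]methyl}-3,3,4-tris(4-hydroxyphenyl)-2-benzofuran-1(3H)-one
Conditions: K2CO3 (base promoter), MeOH/THF, rt; aq. NaH2PO4 to pH 5
Reagents that add atoms: none
Why: Base-mediated methanolysis cleaves the two aryl pivalates and the phenolic silyl ether while a primary alkyl silyl ether is known to persist; carbonate only shuttles protons, and the phthalide, if it opens reversibly in base as phenolphthalein does, should re-close on neutralization.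

Step 6
Reactants: 11 7-{[(tert-butyldimethylsilyl)oxy]methyl}-3,3,4-tris(4-hydroxyphenyl)-2-benzofuran-1(3H)-one
Product: 12 7-{[(tert-butyldimethylsilyl)oxy]methyl}-3,3,4-tris[4-(methoxymethoxy)phenyl]-2-benzofuran-1(3H)-one
Conditions: MOMCl, i-Pr2NEt, CH2Cl2, 0 °C → rt
Reagents that add atoms: chloromethyl methyl ether, COCCl
Why: O-Alkylation of the three phenols as MOM acetals gives groups that tolerate hydride, carbonate in methanol and palladium/copper/amine and leave together with the silyl ether in the final acid step.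

Step 7
Reactants: 12 7-{[(tert-butyldimethylsilyl)oxy]methyl}-3,3,4-tris[4-(methoxymethoxy)phenyl]-2-benzofuran-1(3H)-one
Product: 13 rac-7-{[(tert-butyldimethylsilyl)oxy]methyl}-3,3,4-tris[4-(methoxymethoxy)phenyl]-1,3-dihydro-2-benzofuran-1-ol
Conditions: i-Bu2AlH (DIBAL-H), CH2Cl2, −78 °C; MeOH, then aq. KNaC4H4O6 (Rochelle salt)
Reagents that add atoms: none
Why: Partial reduction of a lactone to the lactol with DIBAL-H stops at the tetrahedral aluminium alkoxide at −78 °C; the new hemiacetal carbon forms as a racemate with no controlling element and is removed in step 8.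

Step 8
Reactants: 13 rac-7-{[(tert-butyldimethylsilyl)oxy]methyl}-3,3,4-tris[4-(methoxymethoxy)phenyl]-1,3-dihydro-2-benzofuran-1-ol
Product: 14 {4-({[tert-butyldimethylsilyl]oxy}methyl)-3-ethynyl-4'-(methoxymethoxy)-[1,1'-biphenyl]-2-yl}bis[4-(methoxymethoxy)phenyl]methanol
Conditions: dimethyl (1-diazo-2-oxopropyl)phosphonate, K2CO3, MeOH/THF, 0 °C → rt
Reagents that add atoms: dimethyl (1-diazo-2-oxopropyl)phosphonate, CC(=O)C(=[N+]=[N-])P(=O)(OC)OC
Why: Seyferth–Gilbert homologation in the Ohira–Bestmann form: the lactol equilibrates with its hydroxy aldehyde under carbonate in methanol, the diazophosphonate anion adds and eliminates dimethyl phosphate, and loss of N2 with a 1,2-hydrogen shift gives the terminal alkyne and the free tertiary carbinol.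

Step 9
Reactants: 14 {4-({[tert-butyldimethylsilyl]oxy}methyl)-3-ethynyl-4'-(methoxymethoxy)-[1,1'-biphenyl]-2-yl}bis[4-(methoxymethoxy)phenyl]methanol, 15 4-iodophenol
Product: 16 4-{[4-({[tert-butyldimethylsilyl]oxy}methyl)-2-{hydroxybis[4-(methoxymethoxy)phenyl]methyl}-4'-(methoxymethoxy)-[1,1'-biphenyl]-3-yl]ethynyl}phenol
Conditions: Pd(PPh3)2Cl2 (cat.), CuI (cat.), Et3N, THF, degassed, rt
Reagents that add atoms: none
Why: Sonogashira coupling: the divalent palladium precatalyst is reduced in situ to zerovalent palladium, which inserts into the aryl iodide at room temperature and takes the acetylide from copper; free iodophenols are tolerated, and the mild temperature should avoid cycloisomerization of the ortho-alkynyl carbinol.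

Step 10
Reactants: 16 4-{[4-({[tert-butyldimethylsilyl]oxy}methyl)-2-{hydroxybis[4-(methoxymethoxy)phenyl]methyl}-4'-(methoxymethoxy)-[1,1'-biphenyl]-3-yl]ethynyl}phenol
Product: 17 selaginellin, 4-[{4'-hydroxy-4-(hydroxymethyl)-3-[(4-hydroxyphenyl)ethynyl]-[1,1'-biphenyl]-2-yl}(4-hydroxyphenyl)methylidene]cyclohexa-2,5-dien-1-one
Conditions: HCl (ca. 1 M, from conc. aq. HCl), MeOH/THF, rt → 40 °C; NaHCO3 to pH 6–7
Reagents that add atoms: none
Why: Acid-catalysed acetal exchange removes the three MOM groups (methanol traps the formaldehyde unit as dimethoxymethane) and solvolyses the silyl ether, and the triaryl carbinol ionizes to a doubly 4-oxyphenyl-stabilized cation that loses the phenolic proton (E1 dehydration) to give the fuchsone-type quinone methide, for which no alkene geometry arises.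

**Compound list**

1 | 4,4'-dihydroxybenzophenone | O=C(c1ccc(O)cc1)c1ccc(O)cc1 | starting material
2 | 4,4'-bis(pivaloyloxy)benzophenone | CC(C)(C)C(=O)Oc1ccc(cc1)C(=O)c1ccc(OC(=O)C(C)(C)C)cc1 | intermediate
3 | tert-butyldimethyl(prop-2-yn-1-yloxy)silane | C#CCO[Si](C)(C)C(C)(C)C | starting material
4 | 4-[(tert-butyldimethylsilyl)oxy]but-2-ynoic acid | CC(C)(C)[Si](C)(C)OCC#CC(=O)O | intermediate
5 | tert-butyl(4-ethynylphenoxy)dimethylsilane | C#Cc1ccc(O[Si](C)(C)C(C)(C)C)cc1 | starting material
6 | lithium 3-{4-[(tert-butyldimethylsilyl)oxy]phenyl}-1,1-bis{4-[(2,2-dimethylpropanoyl)oxy]phenyl}prop-2-yn-1-olate (formed in situ) | [Li+].[O-]C(C#Cc1ccc(O[Si](C)(C)C(C)(C)C)cc1)(c1ccc(OC(=O)C(C)(C)C)cc1)c1ccc(OC(=O)C(C)(C)C)cc1 | intermediate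
7 | 4-[(tert-butyldimethylsilyl)oxy]but-2-ynoyl chloride (formed in situ) | CC(C)(C)[Si](C)(C)OCC#CC(Cl)=O | intermediate
8 | 3-{4-[(tert-butyldimethylsilyl)oxy]phenyl}-1,1-bis{4-[(2,2-dimethylpropanoyl)oxy]phenyl}prop-2-yn-1-yl 4-[(tert-butyldimethylsilyl)oxy]but-2-ynoate | CC(C)(C)[Si](C)(C)OCC#CC(=O)OC(C#Cc1ccc(O[Si](C)(C)C(C)(C)C)cc1)(c1ccc(OC(=O)C(C)(C)C)cc1)c1ccc(OC(=O)C(C)(C)C)cc1 | intermediate
9 | acetylene | C#C | starting material
10 | 4-{4-[(tert-butyldimethylsilyl)oxy]phenyl}-7-{[(tert-butyldimethylsilyl)oxy]methyl}-3,3-bis{4-[(2,2-dimethylpropanoyl)oxy]phenyl}-2-benzofuran-1(3H)-one | CC(C)(C)[Si](C)(C)OCc1ccc(-c2ccc(O[Si](C)(C)C(C)(C)C)cc2)c2c1C(=O)OC2(c1ccc(OC(=O)C(C)(C)C)cc1)c1ccc(OC(=O)C(C)(C)C)cc1 | intermediate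
11 | 7-{[(tert-butyldimethylsilyl)oxy]methyl}-3,3,4-tris(4-hydroxyphenyl)-2-benzofuran-1(3H)-one | CC(C)(C)[Si](C)(C)OCc1ccc(-c2ccc(O)cc2)c2c1C(=O)OC2(c1ccc(O)cc1)c1ccc(O)cc1 | intermediate
12 | 7-{[(tert-butyldimethylsilyl)oxy]methyl}-3,3,4-tris[4-(methoxymethoxy)phenyl]-2-benzofuran-1(3H)-one | CC(C)(C)[Si](C)(C)OCc1ccc(-c2ccc(OCOC)cc2)c2c1C(=O)OC2(c1ccc(OCOC)cc1)c1ccc(OCOC)cc1 | intermediate
13 | rac-7-{[(tert-butyldimethylsilyl)oxy]methyl}-3,3,4-tris[4-(methoxymethoxy)phenyl]-1,3-dihydro-2-benzofuran-1-ol (racemic at the lactol carbon) | CC(C)(C)[Si](C)(C)OCc1ccc(-c2ccc(OCOC)cc2)c2c1C(O)OC2(c1ccc(OCOC)cc1)c1ccc(OCOC)cc1 | intermediate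
14 | {4-({[tert-butyldimethylsilyl]oxy}methyl)-3-ethynyl-4'-(methoxymethoxy)-[1,1'-biphenyl]-2-yl}bis[4-(methoxymethoxy)phenyl]methanol | CC(C)(C)[Si](C)(C)OCc1ccc(-c2ccc(OCOC)cc2)c(c1C#C)C(O)(c1ccc(OCOC)cc1)c1ccc(OCOC)cc1 | intermediate
15 | 4-iodophenol | Oc1ccc(I)cc1 | starting material
16 | 4-{[4-({[tert-butyldimethylsilyl]oxy}methyl)-2-{hydroxybis[4-(methoxymethoxy)phenyl]methyl}-4'-(methoxymethoxy)-[1,1'-biphenyl]-3-yl]ethynyl}phenol | CC(C)(C)[Si](C)(C)OCc1ccc(-c2ccc(OCOC)cc2)c(c1C#Cc1ccc(O)cc1)C(O)(c1ccc(OCOC)cc1)c1ccc(OCOC)cc1 | intermediate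
17 | selaginellin | O=C1C=CC(=C(c2ccc(O)cc2)c2c(-c3ccc(O)cc3)ccc(CO)c2C#Cc2ccc(O)cc2)C=C1 | target

**Count**

Total step count: 10.
Longest linear sequence: 9 steps (1 → 2 → 8 → 10 → 11 → 12 → 13 → 14 → 16 → 17; the branch from 3 through 4 is equally long).

**Steps most likely to fail**

Step 4. Acetylene may oligomerize on the cationic rhodium centre and use up the catalyst, while the low concentration of dissolved gas lets self-coupling of the diyne or a slow acyloxy shift of the propargylic ester gain ground. The fallback sets out from 8 and uses liquid vinyl acetate, in large excess as co-solvent, as an acetylene equivalent under the same [Rh(cod)2]BF4/BINAP catalysis (the known formal cross-cyclotrimerization of 1,6-diynes with enol acetates). The diyne adds across the C=C bond to give 4-{4-[(tert-butyldimethylsilyl)oxy]phenyl}-7-{[(tert-butyldimethylsilyl)oxy]methyl}-3,3-bis{4-[(2,2-dimethylpropanoyl)oxy]phenyl}-1-oxo-1,3,5,6-tetrahydro-2-benzofuran-6-yl acetate F1 (either acetoxy regioisomer serves, racemic, not purified). This loses acetic acid on gentle warming with a trace of Et3N and comes back to the route at 10.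

Step 8. The gem-diaryl lactol may stay closed, so the aldehyde is exposed more slowly than the diazophosphonate decays in carbonate/methanol. The fallback sets out from 13 and uses a Wittig chloromethylenation with Ph3P=CHCl, made from (chloromethyl)triphenylphosphonium chloride and NaN(SiMe3)2 in THF at −78 °C → rt. The strongly basic ylide deprotonates the lactol and intercepts the open aldehyde, giving {3-(2-chloroethenyl)-4-({[tert-butyldimethylsilyl]oxy}methyl)-4'-(methoxymethoxy)-[1,1'-biphenyl]-2-yl}bis[4-(methoxymethoxy)phenyl]methanol F2 as an E/Z mixture. Dehydrochlorination of both isomers with excess LiN(i-Pr)2 in THF (−78 → 0 °C) and protonation returns to the route at 14.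

Step 10. During the prolonged protic-acid treatment that the biaryl MOM ether needs, the freed benzylic hydroxyl or methanol may add across the electron-rich alkyne, and formaldehyde equivalents may alkylate the free phenols. The fallback sets out from 16 and splits the unmasking into two stages. Me2BBr in CH2Cl2 at −78 °C cleaves the three MOM ethers as bromomethyl methyl ether while the primary silyl ether is expected to persist. Aqueous NaHCO3 work-up then lets the carbinol dehydrate to 4-[{4-({[tert-butyldimethylsilyl]oxy}methyl)-4'-hydroxy-3-[(4-hydroxyphenyl)ethynyl]-[1,1'-biphenyl]-2-yl}(4-hydroxyphenyl)methylidene]cyclohexa-2,5-dien-1-one F3. HF·pyridine in THF/pyridine at 0 °C removes the silyl group, so the hydroxymethyl group is set free only when no strong acid is present, and the route is rejoined at 17.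

**Further compounds**

F1 | step 4 | 4-{4-[(tert-butyldimethylsilyl)oxy]phenyl}-7-{[(tert-butyldimethylsilyl)oxy]methyl}-3,3-bis{4-[(2,2-dimethylpropanoyl)oxy]phenyl}-1-oxo-1,3,5,6-tetrahydro-2-benzofuran-6-yl acetate (racemic) | CC(C)(C)[Si](C)(C)OCC1=C2C(=O)OC(c3ccc(OC(=O)C(C)(C)C)cc3)(c3ccc(OC(=O)C(C)(C)C)cc3)C2=C(c2ccc(O[Si](C)(C)C(C)(C)C)cc2)CC1OC(C)=O
F2 | step 8 | {3-(2-chloroethenyl)-4-({[tert-butyldimethylsilyl]oxy}methyl)-4'-(methoxymethoxy)-[1,1'-biphenyl]-2-yl}bis[4-(methoxymethoxy)phenyl]methanol (E/Z mixture) | CC(C)(C)[Si](C)(C)OCc1ccc(-c2ccc(OCOC)cc2)c(c1C=CCl)C(O)(c1ccc(OCOC)cc1)c1ccc(OCOC)cc1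
F3 | step 10 | 4-[{4-({[tert-butyldimethylsilyl]oxy}methyl)-4'-hydroxy-3-[(4-hydroxyphenyl)ethynyl]-[1,1'-biphenyl]-2-yl}(4-hydroxyphenyl)methylidene]cyclohexa-2,5-dien-1-one | CC(C)(C)[Si](C)(C)OCc1ccc(-c2ccc(O)cc2)c(C(=C2C=CC(=O)C=C2)c2ccc(O)cc2)c1C#Cc1ccc(O)cc1
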